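**Retrosynthetic overview**
- Key C–C disconnection at C12–C13 of the acyl chain: octacosan-1-ol 1, oxidised to octacosanal 2, supplies C13–C40; methyl 12-bromododecanoate 3 supplies C1–C12.
- The aldehyde carbon of 2 is used with inverted polarity: its N–H hydrazone 4 acts as a traceless acyl-anion-type carbanion toward the alkyl bromide (N2 is lost in the bond-forming event), giving methyl tetracontanoate 5 with nothing to remove afterwards.
- Ester C–O disconnection last: 5 + tyrosol 6 → target 7 by acyl transfer to the aliphatic OH only, without protecting groups.
- Ring formation: none; the benzene ring is bought with 6.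

Assumption: the acyl chain of the SMILES is read as an unbranched C40 chain (tetracontanoyl). The target has no stereocentre and no stereogenic double bond, so no stereocontrol is needed.

**Step 1**
Reactants: 1 octacosan-1-ol
Product: 2 octacosanal
Conditions: TEMPO (10 mol %), PhI(OAc)2 (1.2 equiv), CHCl3 (amylene-stabilised), 45 °C
Reagents that add atoms: none
Why: The oxoammonium-mediated TEMPO/PhI(OAc)2 oxidation of a primary alcohol stops at the aldehyde when water is absent, and warm chloroform keeps the waxy C28 chain dissolved.

**Step 2**
Reactants: 2 octacosanal; 3 methyl 12-bromododecanoate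
Product: 5 methyl tetracontanoate, via octacosanal hydrazone 4 (not isolated)
Conditions: N2H4·H2O (1.5 equiv), THF, 45 °C, then toluene azeotrope to strip water and excess hydrazine; then 3 (0.75 equiv), Ni(cod)2 (10 mol %), PMe3 (20 mol %), K3PO4 (2 equiv), DBU (20 mol %), 4 Å MS, THF, 60 °C, argon
Reagents that add atoms: hydrazine hydrate, NN.O (its two nitrogen atoms sit in intermediate 4 only and leave as N2; none of its heavy atoms stays in 5)
Why: Proposed new method: in hydrazone 4 the former carbonyl carbon is a carbanion equivalent (azo-anion form of the deprotonated N–H hydrazone, a traceless acyl anion surrogate), so once zerovalent nickel has inserted into the primary C–Br bond of 3 and the deprotonated hydrazone has bound through nitrogen, the alkyl group is passed to carbon through a six-membered transition state and N2 is expelled (Wolff–Kishner-type driving force), joining two carbons that are both electrophilic by nature; the closest known reaction type is the nickel-catalysed deoxygenative cross-coupling of aldehyde N–H hydrazones with aryl and alkyl halides (secure for aryl aldehyde hydrazones), supported by the ruthenium-catalysed hydrazone additions in which aliphatic aldehyde hydrazones do act as alkyl carbanions, and the untested part is pairing a purely aliphatic C28 hydrazone with an unactivated, ester-bearing primary bromide.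

**Step 3**
Reactants: 5 methyl tetracontanoate; 6 tyrosol
Product: 7 2-(4-hydroxyphenyl)ethyl tetracontanoate
Conditions: 6 (3 equiv), p-TsOH·H2O (10 mol %), toluene, reflux, MeOH trapped on 5 Å MS (Soxhlet)
Reagents that add atoms: none
Why: Acid-catalysed transesterification reaches only the primary aliphatic OH of 6, because the phenol is too weak a nucleophile under acid and aryl esters are disfavoured at equilibrium, while removal of methanol and the excess of 6 drive the conversion.

**Compound list**
1 | octacosan-1-ol | CCCCCCCCCCCCCCCCCCCCCCCCCCCCO | starting material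
2 | octacosanal | CCCCCCCCCCCCCCCCCCCCCCCCCCCC=O | intermediate
3 | methyl 12-bromododecanoate | COC(=O)CCCCCCCCCCCBr | starting material
4 | octacosanal hydrazone [(E)-octacosylidenehydrazine] | CCCCCCCCCCCCCCCCCCCCCCCCCCC/C=N/N | intermediate
5 | methyl tetracontanoate | CCCCCCCCCCCCCCCCCCCCCCCCCCCCCCCCCCCCCCCC(=O)OC | intermediate
6 | tyrosol [2-(4-hydroxyphenyl)ethanol] | OCCc1ccc(O)cc1 | starting material
7 | 2-(4-hydroxyphenyl)ethyl tetracontanoate | CCCCCCCCCCCCCCCCCCCCCCCCCCCCCCCCCCCCCCCC(=O)OCCc1ccc(O)cc1 | target

**Totals**
Total step count: 3. Longest linear sequence: 3 steps (1 → 2 → 5 → 7).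

**Steps most likely to fail**

Step 2 (highest risk). The aliphatic hydrazone 4 may be reduced to octacosane, form the azine or be N-alkylated, and the alkylnickel intermediate may lose a β-hydride. The fallback sets out from 2 and comes back at 7, using the classical sulfur-stabilised acyl anion instead of the hydrazone. Aldehyde 2 is condensed with propane-1,3-dithiol (BF3·OEt2, CH2Cl2, 35 °C) to 2-heptacosyl-1,3-dithiane F1. F1 is lithiated with n-BuLi (THF, −20 °C) and alkylated with lithium 12-bromododecanoate (THF/DMPU, −20 °C to rt, then dilute HCl) to give 12-(2-heptacosyl-1,3-dithian-2-yl)dodecanoic acid F2. F2 is esterified with tyrosol 6 (p-TsOH, toluene, Dean–Stark, aliphatic OH only) to 2-(4-hydroxyphenyl)ethyl 12-(2-heptacosyl-1,3-dithian-2-yl)dodecanoate F3. Desulfurisation of F3 with Raney Ni (EtOH/THF, reflux) then delivers 7.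

Step 3. The equilibrium may stall because the C40 ester is poorly soluble and methanol removal is slow. The fallback sets out from 5 and comes back at 7, activating the alcohol instead of the acyl group. Ester 5 is saponified (KOH, EtOH/THF, reflux, then HCl) to tetracontanoic acid F4. F4 is then coupled with tyrosol 6 under Mitsunobu conditions (PPh3, DIAD, THF, 45 °C); the carboxylic acid, far more acidic than the phenol, is the only pronucleophile, so the ester forms at the primary carbon and gives 7.

Step 1. Solubility of the C28 alcohol, partial over-oxidation and air sensitivity of the waxy aldehyde are the concerns. The fallback sets out from 1 and comes back at 2, replacing alcohol oxidation by substitution and elimination. Alcohol 1 is heated with 48 % HBr and catalytic Bu4NBr (110 °C) to give 1-bromooctacosane F5. F5 is treated with anhydrous trimethylamine N-oxide (DMSO/CHCl3, 50 °C); displacement of bromide and loss of trimethylamine from the alkoxyammonium salt give 2 with no path to the acid.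

**Further compounds**
F1 | step 2 | 2-heptacosyl-1,3-dithiane | CCCCCCCCCCCCCCCCCCCCCCCCCCCC1SCCCS1
F2 | step 2 | 12-(2-heptacosyl-1,3-dithian-2-yl)dodecanoic acid | CCCCCCCCCCCCCCCCCCCCCCCCCCCC1(CCCCCCCCCCCC(=O)O)SCCCS1
F3 | step 2 | 2-(4-hydroxyphenyl)ethyl 12-(2-heptacosyl-1,3-dithian-2-yl)dodecanoate | CCCCCCCCCCCCCCCCCCCCCCCCCCCC1(CCCCCCCCCCCC(=O)OCCc2ccc(O)cc2)SCCCS1
F4 | step 3 | tetracontanoic acid | CCCCCCCCCCCCCCCCCCCCCCCCCCCCCCCCCCCCCCCC(=O)O
F5 | step 1 | 1-bromooctacosane | CCCCCCCCCCCCCCCCCCCCCCCCCCCCBr
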